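**Plan**
- Retrosynthesis (germacrane numbering: C6 lactone O–CH, C7 ring-fusion CH, C8 ester carbon, C9 carbinol, C10/C14 enal, C11–C13 methylene lactone, C15 methyl): the ten-membered carbocycle is opened at C9–C10 (alkenyl iodide + aldehyde). Then the C8–O ester bond (invertive esterification), C7–C8 (allylation), the butenolide C7=C11 and its ester C12–O (metathesis, esterification), C6–C7 (vinyl addition) and C1=C10 (Wittig) are cut; C1–C6 with C15 is neryl acetate.
- Forward: neryl acetate → (Z,Z)-iodo acetal enal → lactone ring first (butenolide by RCM, turned into the α-methylene lactone by the allylation) → C8 ester → carbocycle last → release of the enal.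
- Enabling feature: the C9 carbinol sits on the vinylic carbon C10 of the C1=C10 enal (retron of an alkenyl-metal addition to an aldehyde). Both ring olefins have their ring carbons cis (C3/C6 on C4=C5, C2/C9 on C1=C10) and the lactone is trans-fused at C6/C7, so the open chain can fold to a cis,cis-cyclodecadiene without E-olefin strain.
- Stereochemistry: C6 by lipase resolution; C7 by attack anti to the C6 side chain; C8 by the chair allylation transition state followed by Mitsunobu inversion with (S)-2-methylbutanoic acid, which also supplies the side-chain centre; C9 in the ring closure; Z-C4=C5 from nerol, C1=C10 geometry from the (Z)-α-iodoenal.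

Key step: step 14

Remark: partners that bring carbon into the product are numbered and stand under Reactants; the line "Reagents that add atoms" lists unnumbered reagents only.
Assumption: the indium allylation passes through the usual closed chair transition state and therefore gives the C8 epimer of the target, which the invertive esterification corrects.

**Route**

Step 1
Reactants: 1 neryl acetate
Product: 2 (2Z)-3-methyl-6-oxohex-2-en-1-yl acetate
Conditions: O3 (1.0 equiv), CH2Cl2/pyridine, −78 °C; then Me2S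
Reagents that add atoms: ozone, [O-][O+]=O
Why: Chemoselective ozonolysis: ozone cleaves the electron-rich 6,7-olefin much faster than the 2,3-olefin that is deactivated by the allylic acetate, and reductive work-up gives the aldehyde with the Z olefin intact.

Step 2
Reactants: 2 (2Z)-3-methyl-6-oxohex-2-en-1-yl acetate; 3 (triphenylphosphoranylidene)acetaldehyde
Product: 4 (2Z,6E)-3-methyl-8-oxoocta-2,6-dien-1-yl acetate
Conditions: PhMe, 80 °C
Reagents that add atoms: none
Why: Wittig olefination with the stabilised formyl ylide adds two carbons and gives the (E)-enal.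

Step 3
Reactants: 4 (2Z,6E)-3-methyl-8-oxoocta-2,6-dien-1-yl acetate
Product: 5 (2Z,6Z)-7-iodo-3-methyl-8-oxoocta-2,6-dien-1-yl acetate
Conditions: I2, K2CO3, DMAP (20 mol %), THF/H2O 1:1, rt, dark
Reagents that add atoms: iodine, II
Why: Amine-catalysed α-iodination of the enal (conjugate addition of DMAP, iodination of the enolate, E1cB loss of DMAP) gives the (Z)-α-iodoenal, the isomer with the formyl group trans to the chain, which fixes the later C2/C9 cis relationship.

Step 4
Reactants: 5 (2Z,6Z)-7-iodo-3-methyl-8-oxoocta-2,6-dien-1-yl acetate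
Product: 7 (2Z,6Z)-7-iodo-8,8-dimethoxy-3-methylocta-2,6-dien-1-ol, via acetal acetate 6 (not isolated)
Conditions: HC(OMe)3, PPTS (cat.), MeOH, rt; then K2CO3 (cat.), rt
Reagents that add atoms: trimethyl orthoformate, COC(OC)OC; methanol, CO
Why: Acid-catalysed acetalisation with the orthoformate as water scavenger masks the formyl group (C14), and base-catalysed transesterification in the same pot then removes the acetate, to which the acetal and the alkenyl iodide are inert.

Step 5
Reactants: 7 (2Z,6Z)-7-iodo-8,8-dimethoxy-3-methylocta-2,6-dien-1-ol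
Product: 8 (2Z,6Z)-7-iodo-8,8-dimethoxy-3-methylocta-2,6-dienal
Conditions: MnO2 (excess), hexane/CH2Cl2, 0 °C
Reagents that add atoms: none
Why: MnO2 oxidation of the primary allylic alcohol is neutral and heterogeneous, so the Z-trisubstituted enal (as in the nerol to neral case) and the acetal should survive.

Step 6
Reactants: 8 (2Z,6Z)-7-iodo-8,8-dimethoxy-3-methylocta-2,6-dienal; 9 vinylmagnesium bromide
Product: 10 rac-(4Z,8Z)-9-iodo-10,10-dimethoxy-5-methyldeca-1,4,8-trien-3-ol
Conditions: THF, −78 °C; aqueous work-up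
Reagents that add atoms: none
Why: Grignard 1,2-addition to the enal at low temperature gives the bis-allylic alcohol as a racemate, the acetal and the alkenyl iodide being inert at −78 °C.

Step 7
Reactants: 10 rac-(4Z,8Z)-9-iodo-10,10-dimethoxy-5-methyldeca-1,4,8-trien-3-ol
Product: 11 (3S,4Z,8Z)-9-iodo-10,10-dimethoxy-5-methyldeca-1,4,8-trien-3-ol
Conditions: immobilised Candida antarctica lipase B (Novozym 435), vinyl acetate, hexane, 30 °C, to ca. 55% conversion
Reagents that add atoms: none
Why: Lipase-catalysed kinetic resolution by transesterification: the enzyme should acylate the (3R)-alcohol (vinyl as the medium group, the trisubstituted alkenyl arm as the large group) and leave the (3S)-alcohol, which carries the C6 configuration of the target.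

Step 8
Reactants: 11 (3S,4Z,8Z)-9-iodo-10,10-dimethoxy-5-methyldeca-1,4,8-trien-3-ol; 12 2-(bromomethyl)prop-2-enoic acid
Product: 13 (3S,4Z,8Z)-9-iodo-10,10-dimethoxy-5-methyldeca-1,4,8-trien-3-yl 2-(bromomethyl)prop-2-enoate
Conditions: DCC, DMAP (5 mol %), CH2Cl2, 0 °C
Reagents that add atoms: none
Why: Steglich esterification of the secondary alcohol, run cold with little DMAP so that the allylic bromide and the bis-allylic ester are not attacked.

Step 9
Reactants: 13 (3S,4Z,8Z)-9-iodo-10,10-dimethoxy-5-methyldeca-1,4,8-trien-3-yl 2-(bromomethyl)prop-2-enoate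
Product: 14 (5R)-3-(bromomethyl)-5-[(1Z,5Z)-6-iodo-7,7-dimethoxy-2-methylhepta-1,5-dien-1-yl]furan-2(5H)-one
Conditions: Grubbs II catalyst (10 mol %), PhMe, 80 °C, Ar sparge
Reagents that add atoms: none
Why: Ring-closing metathesis: the carbene forms at the monosubstituted vinyl group and closes onto the 1,1-disubstituted acrylate to the five-membered butenolide (C7=C11), the trisubstituted olefins and the alkenyl iodide being too hindered to compete and C6 not being touched.

Step 10
Reactants: 14 (5R)-3-(bromomethyl)-5-[(1Z,5Z)-6-iodo-7,7-dimethoxy-2-methylhepta-1,5-dien-1-yl]furan-2(5H)-one; 15 (tert-butyldimethylsilyloxy)acetaldehyde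
Product: 16 (4R,5R)-4-[(1R)-2-{[tert-butyl(dimethyl)silyl]oxy}-1-hydroxyethyl]-5-[(1Z,5Z)-6-iodo-7,7-dimethoxy-2-methylhepta-1,5-dien-1-yl]-3-methylideneoxolan-2-one
Conditions: In powder (1.5 equiv), THF/H2O 1:1, rt
Reagents that add atoms: none
Why: Indium-mediated Barbier allylation: the allylindium reacts at C7 (SE2′) through a closed chair transition state, on the ring face anti to the C6 side chain (sets C7 trans to C6) and with the aldehyde residue equatorial (sets C8 anti, the 8-epi configuration), and the shift of the double bond delivers the α-methylene lactone.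

Step 11
Reactants: 16 (4R,5R)-4-[(1R)-2-{[tert-butyl(dimethyl)silyl]oxy}-1-hydroxyethyl]-5-[(1Z,5Z)-6-iodo-7,7-dimethoxy-2-methylhepta-1,5-dien-1-yl]-3-methylideneoxolan-2-one; 17 (2S)-2-methylbutanoic acid
Product: 18 (1S)-2-{[tert-butyl(dimethyl)silyl]oxy}-1-{(2R,3S)-2-[(1Z,5Z)-6-iodo-7,7-dimethoxy-2-methylhepta-1,5-dien-1-yl]-4-methylidene-5-oxooxolan-3-yl}ethyl (2S)-2-methylbutanoate
Conditions: PPh3, DIAD, PhMe, 0 °C → rt
Reagents that add atoms: none
Why: Mitsunobu esterification: the carboxylate displaces the oxyphosphonium group at C8 by SN2 with inversion, which corrects C8 and installs the ester, whose own stereocentre comes unchanged from the acid because the carboxyl group is never activated.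

Step 12
Reactants: 18 (1S)-2-{[tert-butyl(dimethyl)silyl]oxy}-1-{(2R,3S)-2-[(1Z,5Z)-6-iodo-7,7-dimethoxy-2-methylhepta-1,5-dien-1-yl]-4-methylidene-5-oxooxolan-3-yl}ethyl (2S)-2-methylbutanoate
Product: 19 (1S)-2-hydroxy-1-{(2R,3S)-2-[(1Z,5Z)-6-iodo-7,7-dimethoxy-2-methylhepta-1,5-dien-1-yl]-4-methylidene-5-oxooxolan-3-yl}ethyl (2S)-2-methylbutanoate
Conditions: HF·pyridine, pyridine, THF, 0 °C → rt
Reagents that add atoms: none
Why: Fluoride-mediated desilylation of the primary TBS ether under buffered, weakly acidic conditions that should avoid 1,2-acyl migration and spare the acetal and the methylene lactone.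

Step 13
Reactants: 19 (1S)-2-hydroxy-1-{(2R,3S)-2-[(1Z,5Z)-6-iodo-7,7-dimethoxy-2-methylhepta-1,5-dien-1-yl]-4-methylidene-5-oxooxolan-3-yl}ethyl (2S)-2-methylbutanoate
Product: 20 (1S)-1-{(2R,3S)-2-[(1Z,5Z)-6-iodo-7,7-dimethoxy-2-methylhepta-1,5-dien-1-yl]-4-methylidene-5-oxooxolan-3-yl}-2-oxoethyl (2S)-2-methylbutanoate
Conditions: Dess–Martin periodinane, pyridine, CH2Cl2, 0 °C; used crude
Reagents that add atoms: none
Why: Dess–Martin oxidation of the primary alcohol under non-basic conditions gives the α-acyloxy aldehyde without epimerisation at C8, and the aldehyde is used at once.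

Step 14
Reactants: 20 (1S)-1-{(2R,3S)-2-[(1Z,5Z)-6-iodo-7,7-dimethoxy-2-methylhepta-1,5-dien-1-yl]-4-methylidene-5-oxooxolan-3-yl}-2-oxoethyl (2S)-2-methylbutanoate
Product: 21 (3aS,4S,5S,6E,10Z,11aR)-6-(dimethoxymethyl)-5-hydroxy-10-methyl-3-methylidene-2-oxo-2,3,3a,4,5,8,9,11a-octahydrocyclodeca[b]furan-4-yl (2S)-2-methylbutanoate
Conditions: CrCl2 (10 equiv), NiCl2 (2 mol %), DMSO/THF 3:1, 2 mM, rt, slow addition of 20
Reagents that add atoms: none
Why: Ni(0) inserts into the C10–I bond with retention of the Z geometry, the alkenyl group is passed to chromium(III), and the alkenylchromium adds to the C9 aldehyde within the same molecule; the closest known reaction type is the Nozaki–Hiyama–Kishi macrocyclisation of iodoalkenyl aldehydes to medium and large carbocycles. The ten-membered carbocycle is closed by C9–C10 bond formation in a 10-exo-trig mode while the lactone ring is already in place. The new stereocentre C9 is controlled by the C8 and C7 stereocentres through the cyclic transition state: with ring carbon C7 antiperiplanar to the forming bond, the acyloxy group beside the carbonyl oxygen and H-8 toward the incoming carbon, the Si face of the aldehyde is attacked and the 8,9-syn (9S) alcohol should result. The step needs chemoselectivity for the aldehyde over lactone, ester and methylene acceptor, which the low basicity and low nucleophilicity of alkenylchromium(III) secure, and it needs ring closure to outrun oligomerisation, which high dilution, the two ring-cis olefins and the trans C6/C7 lactone fusion favour. The cis relationship of C2 and C9 across C1=C10 that the ring requires is already fixed in the (Z)-iodide.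

Step 15
Reactants: 21 (3aS,4S,5S,6E,10Z,11aR)-6-(dimethoxymethyl)-5-hydroxy-10-methyl-3-methylidene-2-oxo-2,3,3a,4,5,8,9,11a-octahydrocyclodeca[b]furan-4-yl (2S)-2-methylbutanoate
Product: 22 (3aS,4S,5S,6E,10Z,11aR)-6-formyl-5-hydroxy-10-methyl-3-methylidene-2-oxo-2,3,3a,4,5,8,9,11a-octahydrocyclodeca[b]furan-4-yl (2S)-2-methylbutanoate
Conditions: PPTS (cat.), acetone/H2O 10:1, rt
Reagents that add atoms: water, O
Why: Acid-catalysed hydrolysis of the allylic dimethyl acetal releases the enal, whose geometry is held by the ring, under conditions mild enough for the ester, the methylene lactone and the allylic alcohol.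

**Compound list**
1 | neryl acetate, (2Z)-3,7-dimethylocta-2,6-dien-1-yl acetate | CC(C)=CCC/C(C)=C\COC(C)=O | starting material
2 | (2Z)-3-methyl-6-oxohex-2-en-1-yl acetate | O=CCC/C(C)=C\COC(C)=O | intermediate
3 | (triphenylphosphoranylidene)acetaldehyde | O=CC=P(c1ccccc1)(c1ccccc1)c1ccccc1 | starting material
4 | (2Z,6E)-3-methyl-8-oxoocta-2,6-dien-1-yl acetate | O=C/C=C/CC/C(C)=C\COC(C)=O | intermediate
5 | (2Z,6Z)-7-iodo-3-methyl-8-oxoocta-2,6-dien-1-yl acetate | O=C/C(I)=C/CC/C(C)=C\COC(C)=O | intermediate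
6 | (2Z,6Z)-7-iodo-8,8-dimethoxy-3-methylocta-2,6-dien-1-yl acetate | COC(OC)/C(I)=C/CC/C(C)=C\COC(C)=O | intermediate
7 | (2Z,6Z)-7-iodo-8,8-dimethoxy-3-methylocta-2,6-dien-1-ol | COC(OC)/C(I)=C/CC/C(C)=C\CO | intermediate
8 | (2Z,6Z)-7-iodo-8,8-dimethoxy-3-methylocta-2,6-dienal | COC(OC)/C(I)=C/CC/C(C)=C\C=O | intermediate
9 | vinylmagnesium bromide | C=C[Mg]Br | starting material
10 | rac-(4Z,8Z)-9-iodo-10,10-dimethoxy-5-methyldeca-1,4,8-trien-3-ol | COC(OC)/C(I)=C/CC/C(C)=C\C(O)C=C | intermediate
11 | (3S,4Z,8Z)-9-iodo-10,10-dimethoxy-5-methyldeca-1,4,8-trien-3-ol | COC(OC)/C(I)=C/CC/C(C)=C\[C@@H](O)C=C | intermediate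
12 | 2-(bromomethyl)prop-2-enoic acid | C=C(CBr)C(=O)O | starting material
13 | (3S,4Z,8Z)-9-iodo-10,10-dimethoxy-5-methyldeca-1,4,8-trien-3-yl 2-(bromomethyl)prop-2-enoate | COC(OC)/C(I)=C/CC/C(C)=C\[C@@H](OC(=O)C(=C)CBr)C=C | intermediate
14 | (5R)-3-(bromomethyl)-5-[(1Z,5Z)-6-iodo-7,7-dimethoxy-2-methylhepta-1,5-dien-1-yl]furan-2(5H)-one | COC(OC)/C(I)=C/CC/C(C)=C\[C@H]1OC(=O)C(CBr)=C1 | intermediate
15 | (tert-butyldimethylsilyloxy)acetaldehyde | CC(C)(C)[Si](C)(C)OCC=O | starting material
16 | (4R,5R)-4-[(1R)-2-{[tert-butyl(dimethyl)silyl]oxy}-1-hydroxyethyl]-5-[(1Z,5Z)-6-iodo-7,7-dimethoxy-2-methylhepta-1,5-dien-1-yl]-3-methylideneoxolan-2-one | C=C1C(=O)O[C@H](/C=C(/C)CC/C=C(\I)C(OC)OC)[C@H]1[C@@H](O)CO[Si](C)(C)C(C)(C)C | intermediate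
17 | (2S)-2-methylbutanoic acid | CC[C@H](C)C(=O)O | starting material
18 | (1S)-2-{[tert-butyl(dimethyl)silyl]oxy}-1-{(2R,3S)-2-[(1Z,5Z)-6-iodo-7,7-dimethoxy-2-methylhepta-1,5-dien-1-yl]-4-methylidene-5-oxooxolan-3-yl}ethyl (2S)-2-methylbutanoate | C=C1C(=O)O[C@H](/C=C(/C)CC/C=C(\I)C(OC)OC)[C@H]1[C@H](OC(=O)[C@@H](C)CC)CO[Si](C)(C)C(C)(C)C | intermediate
19 | (1S)-2-hydroxy-1-{(2R,3S)-2-[(1Z,5Z)-6-iodo-7,7-dimethoxy-2-methylhepta-1,5-dien-1-yl]-4-methylidene-5-oxooxolan-3-yl}ethyl (2S)-2-methylbutanoate | C=C1C(=O)O[C@H](/C=C(/C)CC/C=C(\I)C(OC)OC)[C@H]1[C@H](OC(=O)[C@@H](C)CC)CO | intermediate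
20 | (1S)-1-{(2R,3S)-2-[(1Z,5Z)-6-iodo-7,7-dimethoxy-2-methylhepta-1,5-dien-1-yl]-4-methylidene-5-oxooxolan-3-yl}-2-oxoethyl (2S)-2-methylbutanoate | C=C1C(=O)O[C@H](/C=C(/C)CC/C=C(\I)C(OC)OC)[C@H]1[C@H](OC(=O)[C@@H](C)CC)C=O | intermediate
21 | (3aS,4S,5S,6E,10Z,11aR)-6-(dimethoxymethyl)-5-hydroxy-10-methyl-3-methylidene-2-oxo-2,3,3a,4,5,8,9,11a-octahydrocyclodeca[b]furan-4-yl (2S)-2-methylbutanoate | C=C1C(=O)O[C@@H]2/C=C(/C)CC/C=C(/C(OC)OC)[C@H](O)[C@@H](OC(=O)[C@@H](C)CC)[C@@H]12 | intermediate
22 | (3aS,4S,5S,6E,10Z,11aR)-6-formyl-5-hydroxy-10-methyl-3-methylidene-2-oxo-2,3,3a,4,5,8,9,11a-octahydrocyclodeca[b]furan-4-yl (2S)-2-methylbutanoate (CNP0168436.1) | C=C1C(=O)O[C@@H]2/C=C(/C)CC/C=C(/C=O)[C@H](O)[C@@H](OC(=O)[C@@H](C)CC)[C@@H]12 | target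

**Count**
Total steps: 15. Longest linear sequence: 15 steps (1 → 22); the route is fully linear.

**Steps most likely to fail, with fallbacks**

Step 14. The ring closure may run with poor facial selectivity at C9 (an approach anti to the C8 acyloxy group would give the 9-epimer), or chain-to-chain coupling may outrun cyclisation. The fallback sets out from 20 and no longer relies on the C–C bond formation for the C9 configuration. The same Ni/Cr closure is run and the alcohol mixture, in the unfavourable case mainly (3aS,4S,5R,6E,10Z,11aR)-6-(dimethoxymethyl)-5-hydroxy-10-methyl-3-methylidene-2-oxo-2,3,3a,4,5,8,9,11a-octahydrocyclodeca[b]furan-4-yl (2S)-2-methylbutanoate F1, is oxidised with MnO2 to the macrocyclic enone (3aS,4S,6Z,10Z,11aR)-6-(dimethoxymethyl)-10-methyl-3-methylidene-2,5-dioxo-2,3,3a,4,5,8,9,11a-octahydrocyclodeca[b]furan-4-yl (2S)-2-methylbutanoate F2. C9 is then set by reagent-controlled 1,2-reduction with a Corey–Bakshi–Shibata oxazaborolidine and catecholborane at −78 °C (hydride to the Re face of the ketone; the (S)-catalyst if the α-branched alkenyl arm behaves as the large group). This comes back to the route at 21.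

Step 11. The activated C8 oxygen may be lost by E2 elimination toward C7–H (conjugated diene), or substitution at the hindered carbinol may not occur. The fallback sets out from 16 and replaces the invertive substitution by oxidation and reduction. Dess–Martin oxidation (pyridine buffer, 0 °C) should give the ketone (4S,5R)-4-({[tert-butyl(dimethyl)silyl]oxy}acetyl)-5-[(1Z,5Z)-6-iodo-7,7-dimethoxy-2-methylhepta-1,5-dien-1-yl]-3-methylideneoxolan-2-one F3, which is handled cold because C7–H is activated. Reduction with (S)-Me-CBS and BH3·SMe2 (silyloxymethyl as the small group, the lactone carbon as the large group) should give the alcohol (4R,5R)-4-[(1S)-2-{[tert-butyl(dimethyl)silyl]oxy}-1-hydroxyethyl]-5-[(1Z,5Z)-6-iodo-7,7-dimethoxy-2-methylhepta-1,5-dien-1-yl]-3-methylideneoxolan-2-one F4. Steglich esterification with 17 (DCC, cat. DMAP, retention) comes back to the route at 18.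

Step 9. Ring closure onto the 1,1-disubstituted, bromomethyl-bearing acrylate may be slow, with catalyst decay or loss of the allylic bromide. The fallback sets out from 11 and installs C13 only after the ring is made. Acylation with acryloyl chloride and Et3N gives the acrylate (3S,4Z,8Z)-9-iodo-10,10-dimethoxy-5-methyldeca-1,4,8-trien-3-yl prop-2-enoate F5. RCM on this unhindered acrylate (Grubbs II, CH2Cl2, 40 °C) gives the butenolide (5S)-5-[(1Z,5Z)-6-iodo-7,7-dimethoxy-2-methylhepta-1,5-dien-1-yl]furan-2(5H)-one F6. A Morita–Baylis–Hillman reaction with aqueous formaldehyde (imidazole, THF/H2O) gives (5R)-3-(hydroxymethyl)-5-[(1Z,5Z)-6-iodo-7,7-dimethoxy-2-methylhepta-1,5-dien-1-yl]furan-2(5H)-one F7, and Appel bromination (CBr4, PPh3) comes back to the route at 14.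

**Further compounds**
F1 | step 14 | (3aS,4S,5R,6E,10Z,11aR)-6-(dimethoxymethyl)-5-hydroxy-10-methyl-3-methylidene-2-oxo-2,3,3a,4,5,8,9,11a-octahydrocyclodeca[b]furan-4-yl (2S)-2-methylbutanoate | C=C1C(=O)O[C@@H]2/C=C(/C)CC/C=C(/C(OC)OC)[C@@H](O)[C@@H](OC(=O)[C@@H](C)CC)[C@@H]12
F2 | step 14 | (3aS,4S,6Z,10Z,11aR)-6-(dimethoxymethyl)-10-methyl-3-methylidene-2,5-dioxo-2,3,3a,4,5,8,9,11a-octahydrocyclodeca[b]furan-4-yl (2S)-2-methylbutanoate | C=C1C(=O)O[C@@H]2/C=C(/C)CC/C=C(/C(OC)OC)C(=O)[C@@H](OC(=O)[C@@H](C)CC)[C@@H]12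
F3 | step 11 | (4S,5R)-4-({[tert-butyl(dimethyl)silyl]oxy}acetyl)-5-[(1Z,5Z)-6-iodo-7,7-dimethoxy-2-methylhepta-1,5-dien-1-yl]-3-methylideneoxolan-2-one | C=C1C(=O)O[C@H](/C=C(/C)CC/C=C(\I)C(OC)OC)[C@H]1C(=O)CO[Si](C)(C)C(C)(C)C
F4 | step 11 | (4R,5R)-4-[(1S)-2-{[tert-butyl(dimethyl)silyl]oxy}-1-hydroxyethyl]-5-[(1Z,5Z)-6-iodo-7,7-dimethoxy-2-methylhepta-1,5-dien-1-yl]-3-methylideneoxolan-2-one | C=C1C(=O)O[C@H](/C=C(/C)CC/C=C(\I)C(OC)OC)[C@H]1[C@H](O)CO[Si](C)(C)C(C)(C)C
F5 | step 9 | (3S,4Z,8Z)-9-iodo-10,10-dimethoxy-5-methyldeca-1,4,8-trien-3-yl prop-2-enoate | COC(OC)/C(I)=C/CC/C(C)=C\[C@@H](OC(=O)C=C)C=C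
F6 | step 9 | (5S)-5-[(1Z,5Z)-6-iodo-7,7-dimethoxy-2-methylhepta-1,5-dien-1-yl]furan-2(5H)-one | COC(OC)/C(I)=C/CC/C(C)=C\[C@H]1OC(=O)C=C1
F7 | step 9 | (5R)-3-(hydroxymethyl)-5-[(1Z,5Z)-6-iodo-7,7-dimethoxy-2-methylhepta-1,5-dien-1-yl]furan-2(5H)-one | COC(OC)/C(I)=C/CC/C(C)=C\[C@H]1OC(=O)C(CO)=C1
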